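The isoflavan is traced back to its isoflav-3-ene, and the pyran ring (O1, C2, C3, C4, C4a, C8a) to a 3-aryl-3-(hydroxymethyl)-2,3-dihydrobenzofuran in which the future C4 still hangs outside the ring. The key step exploits the C7 oxygen of ring A, which lies para to C4a: as a phenoxide it pushes C4a from C3 onto the activated exocyclic carbon, so the furan ring grows into the chromene while the electron-rich ring B at C3 carries the charge. The precursor comes in one step from resorcinol and a ring B oxetan-3-ol. Iridium-catalysed hydrogenation then sets C3, and both prenyl groups enter together at the two carbons flanked by two oxygens.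

Key step: step 4

Remark: MOM = methoxymethyl; the target is read as the (3S)-isoflavan; the quaternary centre of 8 is racemic and is erased in step 4; the ligand antipode for step 6 is assumed to be the one that gives 3S and would be fixed in a trial run.

**Route**

Step 1
Reactants: 1 4-bromoresorcinol (4-bromobenzene-1,3-diol)
Product: 2 1-bromo-2,4-bis(methoxymethoxy)benzene
Conditions: NaH, MOMCl, DMF, 0 °C to rt
Reagents that add atoms: chloromethyl methyl ether (MOMCl), COCCl
Why: Williamson-type O-alkylation of both phenoxides should give the bis-acetal, which survives organolithium chemistry and later serves as ortho-directing group.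

Step 2
Reactants: 2 1-bromo-2,4-bis(methoxymethoxy)benzene; 3 oxetan-3-one
Product: 5 3-[2,4-bis(methoxymethoxy)phenyl]oxetan-3-ol, via aryllithium 4 (not isolated)
Conditions: n-BuLi, THF, −78 °C; then 3, −78 to 0 °C; then H2O
Reagents that add atoms: none
Why: Bromine–lithium exchange is faster than ortho-deprotonation at −78 °C, and 1,2-addition of the aryllithium to the strained ketone should give the tertiary oxetanol.

Step 3
Reactants: 5 3-[2,4-bis(methoxymethoxy)phenyl]oxetan-3-ol; 6 resorcinol (benzene-1,3-diol, 3 equiv)
Product: 8 rac-3-[2,4-bis(methoxymethoxy)phenyl]-3-(hydroxymethyl)-2,3-dihydro-1-benzofuran-6-ol, via diaryloxetane 7 (not isolated)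
Conditions: LiN(SO2CF3)2 (10 mol %), Bu4NPF6 (5 mol %), CHCl3, 40 °C
Reagents that add atoms: none
Why: Lithium-catalysed Friedel–Crafts alkylation of a phenol by a 3-aryloxetan-3-ol with loss of water, in which the ring B stabilised oxetanyl cation should attack C4 of resorcinol (ortho to one hydroxyl, para to the other) and that ortho hydroxyl then opens the oxetane 5-exo-tet to the dihydrobenzofuran; the quaternary centre forms racemic.

Step 4
Reactants: 8 rac-3-[2,4-bis(methoxymethoxy)phenyl]-3-(hydroxymethyl)-2,3-dihydro-1-benzofuran-6-ol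
Product: 11 3-[2,4-bis(methoxymethoxy)phenyl]-2H-chromen-7-ol, via oxyphosphonium phenoxide 9 (not isolated), via spirocyclopropane dienone 10 (not isolated)
Conditions: PPh3, DIAD, THF, 0 to 50 °C
Reagents that add atoms: none
Why: Under Mitsunobu activation the phenol is the only acidic partner, so the primary alcohol becomes an oxyphosphonium on a molecule that is now a phenoxide (9); the ring A carbon para to the oxide (C4a) should displace it to give dienone 10, whose C3–C4a bond then heterolyses with rearomatisation to a C3 cation stabilised by ring B, and loss of a C4 proton gives the isoflav-3-ene. The closest known reaction type is the phenoxide-assisted 1,2-aryl shift of Winstein (Ar1-3 participation), that is a neophyl/Wagner–Meerwein ring enlargement as in 9-fluorenylmethanol to phenanthrene. Only the transient cyclopropane is closed (3-exo-tet); the pyran ring is not closed but arises when the dihydrofuran ring takes in the exocyclic carbon as C4. No stereocentre is formed: the racemic quaternary carbon becomes sp2 C3, which is set in step 6. The step needs migration of ring A and not of ring B, and loss of H from C4 and not from C2; the first is secured because only ring A carries a free oxide para to the migrating carbon while ring B is capped as MOM ethers, the second by conjugation of the new double bond with ring A.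

Step 5
Reactants: 11 3-[2,4-bis(methoxymethoxy)phenyl]-2H-chromen-7-ol
Product: 12 3-[2,4-bis(methoxymethoxy)phenyl]-7-(methoxymethoxy)-2H-chromene
Conditions: NaH, MOMCl, DMF, 0 °C to rt
Reagents that add atoms: chloromethyl methyl ether (MOMCl), COCCl
Why: Williamson-type O-alkylation of the phenoxide should install the third acetal, needed as directing group at C7 and removable together with the others.

Step 6
Reactants: 12 3-[2,4-bis(methoxymethoxy)phenyl]-7-(methoxymethoxy)-2H-chromene
Product: 13 (3S)-3-[2,4-bis(methoxymethoxy)phenyl]-7-(methoxymethoxy)-3,4-dihydro-2H-chromene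
Conditions: H2 (50 bar), [Ir(cod)(tBu-PHOX)]BArF (2 mol %), CH2Cl2, rt
Reagents that add atoms: none
Why: Iridium-catalysed asymmetric hydrogenation of a 3-aryl-2H-chromene with a chiral phosphino-oxazoline ligand (tBu-PHOX = 4-tert-butyl-2-[2-(diphenylphosphanyl)phenyl]-4,5-dihydrooxazole; cod = cycloocta-1,5-diene; BArF = tetrakis[3,5-bis(trifluoromethyl)phenyl]borate) should set C3 by catalyst-controlled face selection.

Step 7
Reactants: 13 (3S)-3-[2,4-bis(methoxymethoxy)phenyl]-7-(methoxymethoxy)-3,4-dihydro-2H-chromene; 14 prenyl bromide (1-bromo-3-methylbut-2-ene, 3 equiv)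
Product: 16 (3S)-3-[2,4-bis(methoxymethoxy)-3-(3-methylbut-2-en-1-yl)phenyl]-7-(methoxymethoxy)-8-(3-methylbut-2-en-1-yl)-3,4-dihydro-2H-chromene, via dilithio isoflavan 15 (not isolated)
Conditions: n-BuLi (2.6 equiv), TMEDA, THF, −20 to 0 °C; CuBr·SMe2 (20 mol %), then 14, −40 °C to rt
Reagents that add atoms: none
Why: Directed ortho-metalation should take place at the one C–H of each ring that is flanked by two oxygens (C8 between O1 and the 7-OMOM group, C3' between the two OMOM groups), and copper-catalysed allylation then delivers the prenyl groups at their primary carbon; C3 is not touched.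

Step 8
Reactants: 16 (3S)-3-[2,4-bis(methoxymethoxy)-3-(3-methylbut-2-en-1-yl)phenyl]-7-(methoxymethoxy)-8-(3-methylbut-2-en-1-yl)-3,4-dihydro-2H-chromene
Product: 17 4-[(3S)-7-hydroxy-8-(3-methylbut-2-en-1-yl)-3,4-dihydro-2H-chromen-3-yl]-2-(3-methylbut-2-en-1-yl)benzene-1,3-diol (target)
Conditions: 3 M HCl, MeOH, rt
Reagents that add atoms: none
Why: Acid-catalysed acetal exchange with methanol should remove all three MOM groups, and dilute acid at rt is chosen so that the freed phenols do not add to the neighbouring prenyl double bonds.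

**Compound list**

1 | 4-bromoresorcinol (4-bromobenzene-1,3-diol) | Oc1ccc(Br)c(O)c1 | starting material
2 | 1-bromo-2,4-bis(methoxymethoxy)benzene | COCOc1ccc(Br)c(OCOC)c1 | intermediate
3 | oxetan-3-one | O=C1COC1 | starting material
4 | [2,4-bis(methoxymethoxy)phenyl]lithium | [Li]c1ccc(OCOC)cc1OCOC | intermediate (not isolated)
5 | 3-[2,4-bis(methoxymethoxy)phenyl]oxetan-3-ol | COCOc1ccc(C2(O)COC2)c(OCOC)c1 | intermediate
6 | resorcinol (benzene-1,3-diol) | Oc1cccc(O)c1 | starting material
7 | 4-{3-[2,4-bis(methoxymethoxy)phenyl]oxetan-3-yl}benzene-1,3-diol | COCOc1ccc(C2(c3ccc(O)cc3O)COC2)c(OCOC)c1 | intermediate (not isolated)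
8 | rac-3-[2,4-bis(methoxymethoxy)phenyl]-3-(hydroxymethyl)-2,3-dihydro-1-benzofuran-6-ol | COCOc1ccc(C2(CO)COc3cc(O)ccc32)c(OCOC)c1 | intermediate
9 | {3-[2,4-bis(methoxymethoxy)phenyl]-6-oxido-2,3-dihydro-1-benzofuran-3-yl}methoxy(triphenyl)phosphonium (zwitterion) | COCOc1ccc(C2(CO[P+](c3ccccc3)(c3ccccc3)c3ccccc3)COc3cc([O-])ccc32)c(OCOC)c1 | intermediate (not isolated)
10 | 3-[2,4-bis(methoxymethoxy)phenyl]-3,3a-methano-2,3-dihydro-1-benzofuran-6(3aH)-one (cyclopropane across C3–C3a, cross-conjugated dienone) | O=C1C=CC23CC2(c2ccc(OCOC)cc2OCOC)COC3=C1 | intermediate (not isolated)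
11 | 3-[2,4-bis(methoxymethoxy)phenyl]-2H-chromen-7-ol | COCOc1ccc(C2=Cc3ccc(O)cc3OC2)c(OCOC)c1 | intermediate
12 | 3-[2,4-bis(methoxymethoxy)phenyl]-7-(methoxymethoxy)-2H-chromene | COCOc1ccc(C2=Cc3ccc(OCOC)cc3OC2)c(OCOC)c1 | intermediate
13 | (3S)-3-[2,4-bis(methoxymethoxy)phenyl]-7-(methoxymethoxy)-3,4-dihydro-2H-chromene | COCOc1ccc([C@H]2COc3cc(OCOC)ccc3C2)c(OCOC)c1 | intermediate
14 | prenyl bromide (1-bromo-3-methylbut-2-ene) | CC(C)=CCBr | starting material
15 | (3S)-8-lithio-3-[3-lithio-2,4-bis(methoxymethoxy)phenyl]-7-(methoxymethoxy)-3,4-dihydro-2H-chromene | COCOc1ccc([C@H]2COc3c([Li])c(OCOC)ccc3C2)c(OCOC)c1[Li] | intermediate (not isolated)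
16 | (3S)-3-[2,4-bis(methoxymethoxy)-3-(3-methylbut-2-en-1-yl)phenyl]-7-(methoxymethoxy)-8-(3-methylbut-2-en-1-yl)-3,4-dihydro-2H-chromene | COCOc1ccc([C@H]2COc3c(CC=C(C)C)c(OCOC)ccc3C2)c(OCOC)c1CC=C(C)C | intermediate
17 | 4-[(3S)-7-hydroxy-8-(3-methylbut-2-en-1-yl)-3,4-dihydro-2H-chromen-3-yl]-2-(3-methylbut-2-en-1-yl)benzene-1,3-diol | CC(C)=CCc1c(O)ccc([C@H]2COc3c(ccc(O)c3CC=C(C)C)C2)c1O | target

**Step count and risks**

Total step count: 8. Longest linear sequence: 8 steps (1 → 2 → 5 → 8 → 11 → 12 → 13 → 16 → 17).

Step 4. The ring carbon para to the phenoxide may be too slow to displace the oxyphosphonium. Capture of the activated carbon by the neighbouring acetal oxygen of ring B, migration of ring B, or loss of the C2 proton (giving the enol ether isomer) could then compete. The fallback sets out from 8 and comes back at 11; it separates installation of the leaving group from release of the phenoxide. The phenol of 8 would be acetylated selectively under Schotten–Baumann conditions (Ac2O, aqueous NaOH, 0 °C) to 3-[2,4-bis(methoxymethoxy)phenyl]-3-(hydroxymethyl)-2,3-dihydro-1-benzofuran-6-yl acetate F1. The neopentyl alcohol would then be mesylated (MsCl, Et3N, CH2Cl2, −10 °C) to {6-acetoxy-3-[2,4-bis(methoxymethoxy)phenyl]-2,3-dihydro-1-benzofuran-3-yl}methyl methanesulfonate F2. Treatment with t-BuOK in THF would strip the acetate, and the free phenoxide should then expel the sulfonate through dienone 10 and give 11 in an aprotic medium.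

Step 7. Lithiation may stop after one ring or spread to C6 and C5', and the allyl transfer may occur at the tertiary terminus and give reverse-prenyl isomers. The fallback sets out from 13 and comes back at 16. The dilithio species 15 would be quenched with iodine to (3S)-8-iodo-3-[3-iodo-2,4-bis(methoxymethoxy)phenyl]-7-(methoxymethoxy)-3,4-dihydro-2H-chromene F3, which can be purified and its substitution pattern secured. A double Stille coupling with tributyl(3-methylbut-2-en-1-yl)stannane (Pd(PPh3)4, CuI, CsF, DMF, 60 °C) should then deliver the linear prenyl groups of 16.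

Step 6. Facial discrimination may be poor because the ortho substituent twists ring B out of the alkene plane, or the double bond may migrate to the C2–C3 enol ether position before hydrogen is added. The fallback sets out from 12 and comes back at 13. Hydrogenation over Pd/C (H2, 1 bar, EtOAc, rt) would give racemic 3-[2,4-bis(methoxymethoxy)phenyl]-7-(methoxymethoxy)-3,4-dihydro-2H-chromene F4. Preparative chromatography on a chiral stationary phase (amylose tris(3,5-dimethylphenylcarbamate)) would then separate 13 from (3R)-3-[2,4-bis(methoxymethoxy)phenyl]-7-(methoxymethoxy)-3,4-dihydro-2H-chromene F5, which is set aside.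

**Further compounds**

F1 | step 4 | 3-[2,4-bis(methoxymethoxy)phenyl]-3-(hydroxymethyl)-2,3-dihydro-1-benzofuran-6-yl acetate | COCOc1ccc(C2(CO)COc3cc(OC(C)=O)ccc32)c(OCOC)c1
F2 | step 4 | {6-acetoxy-3-[2,4-bis(methoxymethoxy)phenyl]-2,3-dihydro-1-benzofuran-3-yl}methyl methanesulfonate | COCOc1ccc(C2(COS(C)(=O)=O)COc3cc(OC(C)=O)ccc32)c(OCOC)c1
F3 | step 7 | (3S)-8-iodo-3-[3-iodo-2,4-bis(methoxymethoxy)phenyl]-7-(methoxymethoxy)-3,4-dihydro-2H-chromene | COCOc1ccc([C@H]2COc3c(I)c(OCOC)ccc3C2)c(OCOC)c1I
F4 | step 6 | rac-3-[2,4-bis(methoxymethoxy)phenyl]-7-(methoxymethoxy)-3,4-dihydro-2H-chromene | COCOc1ccc(C2COc3cc(OCOC)ccc3C2)c(OCOC)c1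
F5 | step 6 | (3R)-3-[2,4-bis(methoxymethoxy)phenyl]-7-(methoxymethoxy)-3,4-dihydro-2H-chromene | COCOc1ccc([C@@H]2COc3cc(OCOC)ccc3C2)c(OCOC)c1
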